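## Structural features

The target is an achiral, open-chain assembly of five benzene rings and has no stereocentre. Ring A is a pentasubstituted benzene: methoxy at C1, free hydroxyl at C3, 4-hydroxybenzyl groups at C4 and C6, and at C5, between those two arms, a CH2–CH2 bridge that ends at C1' of ring B; only C2 carries hydrogen. Ring B is a phenol with the bridge ortho and a third 4-hydroxybenzyl group para to its hydroxyl. The three outer rings are plain para-substituted phenols, each joined through a single methylene, so the skeleton consists of three diarylmethane units and one bibenzyl unit. The fragile elements are the five electron-rich phenols and the doubly benzylic methylenes, which are open to oxidation and electrophilic attack, and the one methyl ether, which must stay distinct from the neighbouring ring A phenol. The real difficulty is steric and regiochemical: C5 of ring A lies between two benzyl substituents, and three identical arms must be placed at defined positions on two different rings. The key step exploits the fact that the bridge carbon on C5 can be brought in as a carbonyl carbon already bonded to C5 of ring A and C1' of ring B. The second bridge carbon is then inserted between that carbon and one of the rings by aryl migration, so no cross-coupling is needed at C5.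

## Logic of the disconnections

19 to 18: the five phenolic O–H bonds and the four C–H bonds of the saturated bridge are traced back to five benzyl ethers and a triple bond. One protecting group serves all phenols and is removed in the same operation that saturates the bridge. The forward step must reduce a shielded diarylalkyne completely without cleaving the Ar–CH2–Ar bonds or the methyl ether.

18 to 12 and 13 (through 14, 15, 16 and 17): the bond between the two alkyne carbons and one aryl–C(sp) bond are cut, so that both rings return to a single carbon, the carbonyl carbon of 12, and the extra carbon comes from 13. This turns a bibenzyl problem at a crowded position into a diaryl ketone problem. The forward step requires a small carbanion to add to a carbonyl with three ortho substituents, and the aryl shift to be faster than any other reaction of the carbene.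

12 to 11 and two equivalents of 7: the two CH2–ring A bonds at C4 and C6 are cut. The bromines of 11 sit where the alkoxy groups direct an electrophile, and both arms come from the one zinc reagent 7. The cut is placed after ketone formation because 7 can add to an aldehyde during a slow, hindered coupling, whereas the shielded, non-enolisable ketone of 11 should tolerate it. The demand is two couplings at ortho-flanked C–Br bonds.

11 to 10, and 10 to 3 and 8 (through 9): the oxidation level of the central carbon is adjusted, then the bond from that carbon to ring B is cut. The aryllithium 9 adds to the aldehyde of 3, the most reliable way to make a bond to a hindered carbonyl carbon. The two halves become fragments of similar size. The demand is that addition to the aldehyde outruns halogen–metal exchange with the ring A bromides.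

3 to 2 to 1: the two C–Br bonds and the O–benzyl bond are cut. Compound 1 already has the two ring A oxygens differentiated, so the methyl ether never has to be introduced selectively. The demand is bromination at C2 and C6 and not at C4.

8 to 5 and 7, and 5 to 4: the CH2–ring B bond is cut at the position para to oxygen, then the O–benzyl bond. With bromine and iodine on the same ring in 5, the choice of coupling site becomes a matter of halogen reactivity, and the arm is the same reagent 7 that serves ring A. The demand is coupling at C–I with the C–Br bond left intact for the later lithiation.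

7 to 6: the C–Zn bond is cut, which leads back to 6, a purchased compound that already contains a complete protected outer ring with its methylene. One batch of 7 supplies all three arms. The demand is zinc insertion into an electron-rich benzylic C–Cl bond without Wurtz-type homocoupling, giving a solution stable enough to be stored and titrated.

## Other disconnections considered

Alternative 1: The cut is made inside the three outer phenol rings. Each is traced back to a terminal ynone on a preformed bibenzyl core, the tris(ethynyl ketone) A2, and to the four carbons of Danishefsky's diene A3. Forward, three Diels–Alder additions of A3 to A2, followed by acid-promoted loss of methanol and of the silyl group, would aromatise the adducts to the tris(4-hydroxybenzoyl) compound A1.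
- In favour: six C–C bonds and three rings arise in one metal-free operation. The polarity match of diene and ynone places the hydroxyl para to the acyl group, and the new phenols emerge unprotected.
- Equal or better: in bonds formed per operation this step is better than the chosen key step, and it is its equal in raising no stereochemical question.
- Against: the outer rings are the cheapest part of the structure and can be bought ready-made as 6, so building them solves nothing. A2 presupposes the whole bibenzyl core with three acyl carbons attached, two of them flanking C5 of ring A, so the crowded ring and the bridge must still be made by other means. Terminal ynones are sensitive Michael acceptors. A1 carries three diaryl ketones that must later be reduced to methylenes.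
- Comparison: on structure, the chosen plan reaches the correct oxidation level of all three CH2 links directly. On mechanism, the cycloaddition is dependable but must succeed three times on one molecule, twice at positions flanking C5. On step economy the alternative is clearly longer.

Alternative 2: Ring A itself is disconnected at C4–C5 and C5–C6 into the five-carbon chain of the symmetric 1,3-diketone A5 and the ester carbon of the ring B cinnamate A6. Forward, the dianion of A5 would be acylated at its terminal α-carbon by A6, and the chain would close by intramolecular aldol condensation and dehydration to the resorcinol A4. Its stilbene double bond and benzyl ethers would fall in one later hydrogenation.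
- In favour: the congested ring is assembled from an open chain, so no bond has to be made to a crowded arene, and A5 is symmetric and easy to prepare.
- Equal or better: on the steric point the alternative is better than the chosen plan, which still needs two couplings at ortho-flanked C–Br bonds. Its end game, a single hydrogenation, is the equal of the chosen one.
- Against: the dianion may add in conjugate fashion to the cinnamate and not at the ester carbonyl. Polycarbonyl chains of this kind can also close through oxygen to pyranones or through the wrong carbon. A4 has two equivalent free hydroxyls on ring A, so the single methyl ether would need a statistical mono-methylation, which the chosen plan avoids by starting from 1.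
- Comparison: on mechanism, the chosen route relies on reactions with clearer chemoselectivity. On step economy the two plans are of similar length, but the alternative contains two poorly controlled operations.

Alternative 3: The cut is at the three CH2–aryl bonds on the outer-ring side. The pentabenzyl ether A7 is traced back to the tris(benzylic methyl carbonate) A8 of a bibenzyl core and three equivalents of the boronic acid A9. Forward, zerovalent palladium would ionise each benzylic carbonate to an η3-benzyl complex, and transmetalation from A9 and reductive elimination would form each CH2–aryl bond. A7 is one hydrogenolysis away from 19.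
- In favour: the metal attacks an exocyclic benzylic carbon and not a di-ortho-substituted ring carbon, and the three arms arrive late in one operation.
- Equal or better: A9 is an air-stable purchased partner, easier to handle than the zinc reagent 7, so on reagent handling the alternative is better. Its final deprotection is the equal of the chosen one.
- Against: A8 carries three oxygenated benzylic carbons, two of them ortho to the bridge on ring A, and each must be introduced, brought to the alcohol level and activated. The bridge at C5 still has to be built separately. Benzylic carbonates ortho or para to alkoxy groups ionise and solvolyse easily, and three couplings must all go to completion on one molecule.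
- Comparison: the same three bonds are formed with reversed polarity, and both plans use palladium-catalysed sp2–sp3 coupling of comparable reliability. In step economy the alternative is longer, and it offers no answer of its own to the bridge problem that the chosen key step solves.

Key step: step 9

Remark on the chemistry: 2-bromo-4-iodophenol (4) is assumed to be purchasable. The zinc reagent 7 is made once and kept under argon as a titrated THF solution, from which portions are drawn for steps 5 and 8. The benzyl arms on ring A are attached after the carbonyl carbon has become a diaryl ketone, because a benzylic zinc halide can add to a free aldehyde during a slow coupling.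

Step 1
Reactants: 1 3-hydroxy-5-methoxybenzaldehyde
Product: 2 3-(benzyloxy)-5-methoxybenzaldehyde
Conditions: BnBr, K2CO3, DMF, 25 °C
Reagents that add atoms: benzyl bromide, BrCc1ccccc1
Why: Williamson ether synthesis; the phenoxide is O-alkylated by the benzylic bromide and the aldehyde is inert to carbonate.

Step 2
Reactants: 2 3-(benzyloxy)-5-methoxybenzaldehyde
Product: 3 3-(benzyloxy)-2,6-dibromo-5-methoxybenzaldehyde
Conditions: NBS (2.1 equiv), MeCN, 0 to 25 °C
Reagents that add atoms: N-bromosuccinimide, O=C1CCC(=O)N1Br
Why: Electrophilic aromatic bromination; C2 and C6 are each para to one alkoxy group and ortho to the other, the positions brominated first in 3,5-dialkoxybenzaldehydes, whereas C4 is only ortho to both and is deactivated further once two bromines are in place.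

Step 3
Reactants: 4 2-bromo-4-iodophenol
Product: 5 1-(benzyloxy)-2-bromo-4-iodobenzene
Conditions: BnBr, K2CO3, DMF, 25 °C
Reagents that add atoms: benzyl bromide, BrCc1ccccc1
Why: Williamson ether synthesis on a halophenol; neither aryl halide reacts under these conditions.

Step 4
Reactants: 6 4-(benzyloxy)benzyl chloride
Product: 7 [4-(benzyloxy)benzyl]zinc chloride (titrated THF solution)
Conditions: Zn dust (1.5 equiv), LiCl (1.5 equiv), THF, 25 °C; filtered, aliquot titrated with I2
Reagents that add atoms: zinc, [Zn]
Why: Direct oxidative insertion of zinc into a benzylic C–Cl bond, assisted by LiCl, which solubilises the organozinc and keeps the metal surface active. Benzylic zinc chlorides made this way keep in THF under argon, so one batch can supply steps 5 and 8.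

Step 5
Reactants: 5 1-(benzyloxy)-2-bromo-4-iodobenzene, 7 [4-(benzyloxy)benzyl]zinc chloride
Product: 8 1-(benzyloxy)-4-[4-(benzyloxy)benzyl]-2-bromobenzene
Conditions: 7 (1.2 equiv), Pd(PPh3)4 (2 mol %), THF, 25 °C
Reagents that add atoms: none
Why: Negishi coupling; zerovalent palladium inserts into the C–I bond far faster than into the electron-rich C–Br bond ortho to the benzyloxy group, so the bromide needed in step 6 should be retained.

Step 6
Reactants: 8 1-(benzyloxy)-4-[4-(benzyloxy)benzyl]-2-bromobenzene, 3 3-(benzyloxy)-2,6-dibromo-5-methoxybenzaldehyde
Product: 10 [3-(benzyloxy)-2,6-dibromo-5-methoxyphenyl]{2-(benzyloxy)-5-[4-(benzyloxy)benzyl]phenyl}methanol (racemic), via aryllithium 9 (not isolated)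
Conditions: 8, n-BuLi (1.0 equiv), THF, −78 °C; then 3, −78 to 0 °C; H2O
Reagents that add atoms: none
Why: Bromine–lithium exchange followed by 1,2-addition of the aryllithium to the aldehyde, which at −78 °C should be much faster than exchange with the ring A bromides; the carbinol centre forms as a racemate and is erased in step 7.

Step 7
Reactants: 10 [3-(benzyloxy)-2,6-dibromo-5-methoxyphenyl]{2-(benzyloxy)-5-[4-(benzyloxy)benzyl]phenyl}methanol
Product: 11 [3-(benzyloxy)-2,6-dibromo-5-methoxyphenyl]{2-(benzyloxy)-5-[4-(benzyloxy)benzyl]phenyl}methanone
Conditions: Dess–Martin periodinane, CH2Cl2, 25 °C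
Reagents that add atoms: none
Why: Dess–Martin oxidation of a secondary diaryl carbinol under near-neutral conditions; the benzyl ethers and the doubly benzylic methylene should not be attacked.

Step 8
Reactants: 11 [3-(benzyloxy)-2,6-dibromo-5-methoxyphenyl]{2-(benzyloxy)-5-[4-(benzyloxy)benzyl]phenyl}methanone, 7 [4-(benzyloxy)benzyl]zinc chloride (3 equiv)
Product: 12 [3-(benzyloxy)-2,6-bis[4-(benzyloxy)benzyl]-5-methoxyphenyl]{2-(benzyloxy)-5-[4-(benzyloxy)benzyl]phenyl}methanone
Conditions: 7 (3 equiv), Pd(OAc)2 (5 mol %), SPhos (10 mol %), THF, 50 °C
Reagents that add atoms: none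
Why: Twofold Negishi coupling; the ortho carbonyl activates both C–Br bonds toward oxidative addition and the bulky biaryl phosphine is suited to di-ortho-substituted aryl bromides. The shielded, non-enolisable diaryl ketone should not be attacked by the organozinc, which an aldehyde at this position could be.

Step 9
Reactants: 12 [3-(benzyloxy)-2,6-bis[4-(benzyloxy)benzyl]-5-methoxyphenyl]{2-(benzyloxy)-5-[4-(benzyloxy)benzyl]phenyl}methanone, 13 trimethylsilyldiazomethane
Product: 18 1-(benzyloxy)-2,4-bis[4-(benzyloxy)benzyl]-3-({2-(benzyloxy)-5-[4-(benzyloxy)benzyl]phenyl}ethynyl)-5-methoxybenzene, via lithiated silyldiazomethane 14 (not isolated), via alkoxide adduct 15 (not isolated), via diazoalkene 16 (not isolated), via alkylidene carbene 17 (not isolated)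
Conditions: 13 (2 equiv), n-BuLi, THF, −78 °C; then 12, −78 °C, then warm to reflux; aq NH4Cl
Reagents that add atoms: none
Why: Deprotonation of 13 gives 14, which adds to the carbonyl carbon of 12 to give the lithium alkoxide 15; the ortho benzyloxy oxygen of ring B can coordinate lithium and guide the reagent to the carbonyl. Peterson-type elimination of lithium trimethylsilanolate from 15 gives the diazoalkene 16, which loses dinitrogen to the alkylidene carbene 17. A 1,2-shift of one aryl group from the former carbonyl carbon to the carbene carbon then gives alkyne 18, so the step forms the bond between the two bridge carbons and one new aryl–C(sp) bond. The closest known reaction type is the Colvin rearrangement of diaryl ketones, a shift of the Fritsch–Buttenberg–Wiechell kind. No ring is closed and no stereocentre is formed. Only chemoselectivity is needed: the aryl shift must outrun 1,5-insertion of the carbene into the benzylic C–H bonds of the ortho arms on ring A and attack on the ether oxygen ortho on ring B. Electron-rich aryl groups migrate very readily to the electron-poor carbene carbon, and either ring may migrate because both paths end in the same alkyne. The ketone has no α-hydrogen, so enolisation cannot compete with addition; shielding by three ortho substituents is the limiting factor and is met with excess reagent and warming.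

Step 10
Reactants: 18 1-(benzyloxy)-2,4-bis[4-(benzyloxy)benzyl]-3-({2-(benzyloxy)-5-[4-(benzyloxy)benzyl]phenyl}ethynyl)-5-methoxybenzene
Product: 19 2,4-bis(4-hydroxybenzyl)-3-{2-[2-hydroxy-5-(4-hydroxybenzyl)phenyl]ethyl}-5-methoxyphenol (CNP0134121.0)
Conditions: H2 (1–3 atm), 10% Pd/C, THF–MeOH, 25 °C
Reagents that add atoms: none
Why: Heterogeneous catalytic hydrogenation; the alkyne is saturated through the cis-stilbene and the five aryl benzyl ethers are hydrogenolysed to phenols and toluene. The diarylmethane C–C bonds and the aryl methyl ether are stable to Pd/C at ambient temperature.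

## Compound list

1 | 3-hydroxy-5-methoxybenzaldehyde | COc1cc(O)cc(C=O)c1 | starting material
2 | 3-(benzyloxy)-5-methoxybenzaldehyde | COc1cc(OCc2ccccc2)cc(C=O)c1 | intermediate
3 | 3-(benzyloxy)-2,6-dibromo-5-methoxybenzaldehyde | COc1cc(OCc2ccccc2)c(Br)c(C=O)c1Br | intermediate
4 | 2-bromo-4-iodophenol | Oc1ccc(I)cc1Br | starting material
5 | 1-(benzyloxy)-2-bromo-4-iodobenzene | Brc1cc(I)ccc1OCc1ccccc1 | intermediate
6 | 4-(benzyloxy)benzyl chloride | ClCc1ccc(OCc2ccccc2)cc1 | starting material
7 | [4-(benzyloxy)benzyl]zinc chloride (titrated THF solution) | Cl[Zn]Cc1ccc(OCc2ccccc2)cc1 | intermediate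
8 | 1-(benzyloxy)-4-[4-(benzyloxy)benzyl]-2-bromobenzene | Brc1cc(Cc2ccc(OCc3ccccc3)cc2)ccc1OCc1ccccc1 | intermediate
9 | {2-(benzyloxy)-5-[4-(benzyloxy)benzyl]phenyl}lithium | [Li]c1cc(Cc2ccc(OCc3ccccc3)cc2)ccc1OCc1ccccc1 | intermediate (not isolated)
10 | [3-(benzyloxy)-2,6-dibromo-5-methoxyphenyl]{2-(benzyloxy)-5-[4-(benzyloxy)benzyl]phenyl}methanol (racemic) | COc1cc(OCc2ccccc2)c(Br)c(C(O)c2cc(Cc3ccc(OCc4ccccc4)cc3)ccc2OCc2ccccc2)c1Br | intermediate
11 | [3-(benzyloxy)-2,6-dibromo-5-methoxyphenyl]{2-(benzyloxy)-5-[4-(benzyloxy)benzyl]phenyl}methanone | COc1cc(OCc2ccccc2)c(Br)c(C(=O)c2cc(Cc3ccc(OCc4ccccc4)cc3)ccc2OCc2ccccc2)c1Br | intermediate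
12 | [3-(benzyloxy)-2,6-bis[4-(benzyloxy)benzyl]-5-methoxyphenyl]{2-(benzyloxy)-5-[4-(benzyloxy)benzyl]phenyl}methanone | COc1cc(OCc2ccccc2)c(Cc2ccc(OCc3ccccc3)cc2)c(C(=O)c2cc(Cc3ccc(OCc4ccccc4)cc3)ccc2OCc2ccccc2)c1Cc1ccc(OCc2ccccc2)cc1 | intermediate
13 | trimethylsilyldiazomethane | C[Si](C)(C)C=[N+]=[N-] | starting material
14 | lithium (trimethylsilyl)diazomethanide | [Li]C(=[N+]=[N-])[Si](C)(C)C | intermediate (not isolated)
15 | lithium alkoxide from addition of 14 to the carbonyl of 12: lithium [3-(benzyloxy)-2,6-bis[4-(benzyloxy)benzyl]-5-methoxyphenyl]{2-(benzyloxy)-5-[4-(benzyloxy)benzyl]phenyl}[diazo(trimethylsilyl)methyl]methanolate (racemic) | COc1cc(OCc2ccccc2)c(Cc2ccc(OCc3ccccc3)cc2)c(C(O[Li])(C(=[N+]=[N-])[Si](C)(C)C)c2cc(Cc3ccc(OCc4ccccc4)cc3)ccc2OCc2ccccc2)c1Cc1ccc(OCc2ccccc2)cc1 | intermediate (not isolated)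
16 | 2-[3-(benzyloxy)-2,6-bis[4-(benzyloxy)benzyl]-5-methoxyphenyl]-2-{2-(benzyloxy)-5-[4-(benzyloxy)benzyl]phenyl}-1-diazoethene | COc1cc(OCc2ccccc2)c(Cc2ccc(OCc3ccccc3)cc2)c(C(=C=[N+]=[N-])c2cc(Cc3ccc(OCc4ccccc4)cc3)ccc2OCc2ccccc2)c1Cc1ccc(OCc2ccccc2)cc1 | intermediate (not isolated)
17 | 2-[3-(benzyloxy)-2,6-bis[4-(benzyloxy)benzyl]-5-methoxyphenyl]-2-{2-(benzyloxy)-5-[4-(benzyloxy)benzyl]phenyl}ethenylidene (alkylidene carbene) | COc1cc(OCc2ccccc2)c(Cc2ccc(OCc3ccccc3)cc2)c(C(=[C])c2cc(Cc3ccc(OCc4ccccc4)cc3)ccc2OCc2ccccc2)c1Cc1ccc(OCc2ccccc2)cc1 | intermediate (not isolated)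
18 | 1-(benzyloxy)-2,4-bis[4-(benzyloxy)benzyl]-3-({2-(benzyloxy)-5-[4-(benzyloxy)benzyl]phenyl}ethynyl)-5-methoxybenzene | COc1cc(OCc2ccccc2)c(Cc2ccc(OCc3ccccc3)cc2)c(C#Cc2cc(Cc3ccc(OCc4ccccc4)cc3)ccc2OCc2ccccc2)c1Cc1ccc(OCc2ccccc2)cc1 | intermediate
19 | 2,4-bis(4-hydroxybenzyl)-3-{2-[2-hydroxy-5-(4-hydroxybenzyl)phenyl]ethyl}-5-methoxyphenol (CNP0134121.0) | COc1cc(O)c(Cc2ccc(O)cc2)c(CCc2cc(Cc3ccc(O)cc3)ccc2O)c1Cc1ccc(O)cc1 | target

## Step count and least certain steps

Total: 10 steps. Longest linear sequence: 7 steps (steps 1, 2, 6, 7, 8, 9, 10; the branches that enter through steps 3 and 5 or through steps 4 and 5 are equally long).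

Step 9 (key step). The most likely failure is that the lithiated diazo reagent does not add to the carbonyl, which is shielded by three ortho substituents, before it decomposes on warming. The second is diversion of the carbene into C–H insertion at an ortho benzylic methylene or attack on the ortho ether oxygen before the aryl shift. Compound 13 is toxic by inhalation and is handled only as a solution in a closed system. Fallback: it sets out from 3 and 8 and returns at 18, building the alkyne on the aldehyde carbon and attaching ring B at the unhindered alkyne terminus. Aldehyde 3 with dimethyl (1-diazo-2-oxopropyl)phosphonate and K2CO3 in MeOH should give 1-(benzyloxy)-2,4-dibromo-3-ethynyl-5-methoxybenzene F1. Bromide 8 is lithiated to 9 as in step 6 and quenched with iodine to give 1-(benzyloxy)-4-[4-(benzyloxy)benzyl]-2-iodobenzene F2. Sonogashira coupling of F1 with F2 (PdCl2(PPh3)2, CuI, Et3N, THF, 25 °C), where the iodide reacts in preference to the ortho-flanked bromides, should give the dibromo diarylalkyne F3. Twofold Negishi coupling of F3 with 7 under the conditions of step 8, here next to a slim alkyne instead of an aroyl group, should give 18.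

Step 8. The second coupling may stall at the more crowded C–Br bond, with reductive loss of bromine or homocoupling of the zinc reagent taking over, on a late and valuable intermediate. Fallback: it sets out from 3 and returns at 12, putting the arms on before the ketone exists with the aldehyde masked. Aldehyde 3 with trimethyl orthoformate and catalytic p-TsOH in MeOH gives the dimethyl acetal F4. Twofold Negishi coupling of F4 with 7 (Pd(OAc)2, SPhos) gives the dibenzylated acetal F5, which aqueous HCl in THF converts to 3-(benzyloxy)-2,6-bis[4-(benzyloxy)benzyl]-5-methoxybenzaldehyde F6. Addition of aryllithium 9, made from 8 as in step 6, to F6 gives the carbinol F7, and Dess–Martin oxidation of F7 gives 12.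

Step 5. Halogen selectivity may be lost, with coupling also at the C–Br bond, or the zinc reagent may homocouple under palladium instead of coupling. Fallback: it sets out from 5 and returns at 8 using polar chemistry instead of cross-coupling. Iodine–magnesium exchange on 5 with iPrMgCl·LiCl in THF at −20 °C, which leaves the bromide alone, gives the aryl Grignard reagent F8. Addition of F8 to purchased 4-(benzyloxy)benzaldehyde gives the diaryl carbinol F9. Ionic deoxygenation of F9 with Et3SiH and BF3·OEt2 in CH2Cl2 at −20 °C gives 8.

Step 10. The ring B benzyl ether ortho to the bridge may be hydrogenolysed before the shielded alkyne is saturated, letting the freed phenol cyclise onto the triple bond. The catalyst may also be poisoned by metal or phosphine residues from earlier steps. Fallback: it sets out from 18 and returns at 19, separating the two tasks. Diimide reduction (p-toluenesulfonyl hydrazide, NaOAc, DME–H2O, reflux) saturates the alkyne with all ethers intact to give the pentabenzyl ether of the target F10. BCl3 with pentamethylbenzene as cation scavenger in CH2Cl2 at −78 °C then removes the five benzyl groups from F10 and leaves the methyl ether, giving 19.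

## Further compounds

F1 | step 9 | 1-(benzyloxy)-2,4-dibromo-3-ethynyl-5-methoxybenzene | COc1cc(OCc2ccccc2)c(Br)c(C#C)c1Br
F2 | step 9 | 1-(benzyloxy)-4-[4-(benzyloxy)benzyl]-2-iodobenzene | Ic1cc(Cc2ccc(OCc3ccccc3)cc2)ccc1OCc1ccccc1
F3 | step 9 | 1-(benzyloxy)-2,4-dibromo-3-({2-(benzyloxy)-5-[4-(benzyloxy)benzyl]phenyl}ethynyl)-5-methoxybenzene | COc1cc(OCc2ccccc2)c(Br)c(C#Cc2cc(Cc3ccc(OCc4ccccc4)cc3)ccc2OCc2ccccc2)c1Br
F4 | step 8 | 1-(benzyloxy)-2,4-dibromo-3-(dimethoxymethyl)-5-methoxybenzene | COc1cc(OCc2ccccc2)c(Br)c(C(OC)OC)c1Br
F5 | step 8 | 1-(benzyloxy)-2,4-bis[4-(benzyloxy)benzyl]-3-(dimethoxymethyl)-5-methoxybenzene | COc1cc(OCc2ccccc2)c(Cc2ccc(OCc3ccccc3)cc2)c(C(OC)OC)c1Cc1ccc(OCc2ccccc2)cc1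
F6 | step 8 | 3-(benzyloxy)-2,6-bis[4-(benzyloxy)benzyl]-5-methoxybenzaldehyde | COc1cc(OCc2ccccc2)c(Cc2ccc(OCc3ccccc3)cc2)c(C=O)c1Cc1ccc(OCc2ccccc2)cc1
F7 | step 8 | [3-(benzyloxy)-2,6-bis[4-(benzyloxy)benzyl]-5-methoxyphenyl]{2-(benzyloxy)-5-[4-(benzyloxy)benzyl]phenyl}methanol (racemic) | COc1cc(OCc2ccccc2)c(Cc2ccc(OCc3ccccc3)cc2)c(C(O)c2cc(Cc3ccc(OCc4ccccc4)cc3)ccc2OCc2ccccc2)c1Cc1ccc(OCc2ccccc2)cc1
F8 | step 5 | [4-(benzyloxy)-3-bromophenyl]magnesium chloride | Cl[Mg]c1ccc(OCc2ccccc2)c(Br)c1
F9 | step 5 | [4-(benzyloxy)-3-bromophenyl][4-(benzyloxy)phenyl]methanol (racemic) | OC(c1ccc(OCc2ccccc2)cc1)c1ccc(OCc2ccccc2)c(Br)c1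
F10 | step 10 | 1-(benzyloxy)-2,4-bis[4-(benzyloxy)benzyl]-3-(2-{2-(benzyloxy)-5-[4-(benzyloxy)benzyl]phenyl}ethyl)-5-methoxybenzene | COc1cc(OCc2ccccc2)c(Cc2ccc(OCc3ccccc3)cc2)c(CCc2cc(Cc3ccc(OCc4ccccc4)cc3)ccc2OCc2ccccc2)c1Cc1ccc(OCc2ccccc2)cc1
A1 | alternative 1 | {4-(benzyloxy)-3-{2-[3-(benzyloxy)-2,6-bis(4-hydroxybenzoyl)-5-methoxyphenyl]ethyl}phenyl}(4-hydroxyphenyl)methanone | COc1cc(OCc2ccccc2)c(C(=O)c2ccc(O)cc2)c(CCc2cc(C(=O)c3ccc(O)cc3)ccc2OCc2ccccc2)c1C(=O)c1ccc(O)cc1
A2 | alternative 1 | tris(ethynyl ketone) of the protected bibenzyl core: 1-{4-(benzyloxy)-3-{2-[3-(benzyloxy)-5-methoxy-2,6-di(prop-2-ynoyl)phenyl]ethyl}phenyl}prop-2-yn-1-one | COc1cc(OCc2ccccc2)c(C(=O)C#C)c(CCc2cc(C(=O)C#C)ccc2OCc2ccccc2)c1C(=O)C#C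
A3 | alternative 1 | Danishefsky's diene, (E)-1-methoxy-3-(trimethylsilyloxy)buta-1,3-diene | CO/C=C/C(=C)O[Si](C)(C)C
A4 | alternative 2 | 4,6-bis[4-(benzyloxy)benzyl]-5-[(E)-2-{2-(benzyloxy)-5-[4-(benzyloxy)benzyl]phenyl}ethenyl]benzene-1,3-diol | Oc1cc(O)c(Cc2ccc(OCc3ccccc3)cc2)c(/C=C/c2cc(Cc3ccc(OCc4ccccc4)cc3)ccc2OCc2ccccc2)c1Cc1ccc(OCc2ccccc2)cc1
A5 | alternative 2 | 1,7-bis[4-(benzyloxy)phenyl]heptane-3,5-dione | O=C(CCc1ccc(OCc2ccccc2)cc1)CC(=O)CCc1ccc(OCc2ccccc2)cc1
A6 | alternative 2 | methyl (E)-3-{2-(benzyloxy)-5-[4-(benzyloxy)benzyl]phenyl}prop-2-enoate | COC(=O)/C=C/c1cc(Cc2ccc(OCc3ccccc3)cc2)ccc1OCc1ccccc1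
A7 | alternative 3 | 1-(benzyloxy)-2,4-bis[4-(benzyloxy)benzyl]-3-(2-{2-(benzyloxy)-5-[4-(benzyloxy)benzyl]phenyl}ethyl)-5-methoxybenzene | COc1cc(OCc2ccccc2)c(Cc2ccc(OCc3ccccc3)cc2)c(CCc2cc(Cc3ccc(OCc4ccccc4)cc3)ccc2OCc2ccccc2)c1Cc1ccc(OCc2ccccc2)cc1
A8 | alternative 3 | tris(benzylic methyl carbonate) of the protected bibenzyl core | COc1cc(OCc2ccccc2)c(COC(=O)OC)c(CCc2cc(COC(=O)OC)ccc2OCc2ccccc2)c1COC(=O)OC
A9 | alternative 3 | 4-(benzyloxy)phenylboronic acid | OB(O)c1ccc(OCc2ccccc2)cc1
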